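The readings come from a simulation with made-up constants; noise was put on by code.

| flask | J | L | remark | time |
|---|---|---|---|---|
| spring | 0.050 M | 5.1 mol% | run made earlier |  |
| dawn | 0.11 M | 5.1 mol% | run made earlier |  |
| summer | 0.31 M | 5.1 mol% | run made earlier |  |
| red | 0.040 M | 5.1 mol% |  | 8.0 min |
| grey | 0.080 M | 5.1 mol% |  | 8.0 min |
| amber | 0.15 M | 5.1 mol% |  | 8.0 min |
| green | 0.30 M | 5.1 mol% |  | 8.0 min |

| spring: time / min | spring: Q / % | dawn: time / min | dawn: Q / % | summer: time / min | summer: Q / % |
|---|---|---|---|---|---|
| 1.50 | 34.1 | 1.50 | 37.0 | 1.50 | 31.7 |
| 3.00 | 41.5 | 3.00 | 38.3 | 3.00 | 28.3 |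
| 5.00 | 43.2 | 5.00 | 38.1 | 5.00 | 29.7 |
| 6.00 | 41.7 | 6.00 | 39.4 | 6.00 | 30.7 |
| 8.00 | 42.8 | 8.00 | 41.4 | 8.00 | 31.4 |

(readings scatter by 1 percentage point)

- a reading or a percentage of Q counts all its forms, free or not
- "hardly changes" means that all values lie within two and a half points (for a concentration: within two and a half percent of the largest)

* amount of Q at the end, in percent of the J charged for red, grey, amber, green, in this order
* how the row runs (hardly changes / rises all the way / rises, then falls / falls, then rises / falls all the way)

1. I began with the easy step: I averaged the last three readings of each run, from 5.00 min on, since the runs looked nearly level by then. That gave 42.6% of Q for spring, 39.6% for dawn and 30.6% for summer.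

2. I then worked with what did not become Q. I divided that share by the share of Q and called the result the loss ratio, the parts of J charged that ended as something else for each part that ended as Q; spring read 1.35, and summer read 2.27.

3. At this fixed loading, I drew a straight line through those two values, which rose by 3.53 M⁻¹. Each flask's charge then gives one number, and Q is one part in one plus that number.

4. To test whether one number was enough, I used dawn, which the line had not seen. The line gave a loss ratio of 1.56, so 39.0% of Q, a gap of 0.60 percentage points from the reading, with a scatter of 1 point per reading.

5. My row was 43.2%, 40.7%, 37.0% and 30.9%, falling all the way.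

The forecast, which held that “the plateau falls almost linearly with” the charge of J, gave 43%, 41%, 37.5% and 31%, so falls all the way, and its amber value stood 0.5 points above mine.

The flasks gave 44.4%, 40.5%, 36.1% and 30.7%, so falls all the way.

    J + L → X (k = 7.72 M⁻¹ s⁻¹)
    X → L + Q (k = 0.374 s⁻¹)
    D ⇌ Q, rate k3*(cs3 - [Q]) while solid is left; crystals form when [Q] > cs3 (solubility = 0.0580 M, k = 0.724 s⁻¹)
    2 J → E (k = 0.470 M⁻¹ s⁻¹)

The end values gave red a loss ratio of 1.25, in parts of J charged, which is lower than spring's 1.35, and green gave 2.26, beside summer's 2.27. At the red charge, the first half-life of J by the turning of two J into E, taken by itself, was 0.443 min, shorter than the 0.73 min by the turning of J + L into X with the other concentrations held at their charge. Red had done half of its turning of two J into E by 0.196 min, and 98% of it by 1.60 min.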